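Ring B is disconnected at its C1'–C2' bond. It carries four contiguous oxygens (C2'–C5'), a lone hydrogen (C6') and the C3 substituent on C1'. This is the pattern produced when a squarate-derived 4-alkenyl-4-hydroxy-2,3-dimethoxycyclobutenone is heated. In one operation the four-membered ring opens to a dienylketene that closes ring B as a hydroquinone directly on C3, which spares any cross-coupling at the congested C3–C1' junction. The precursor is the adduct of dimethyl squarate with an E-vinyllithium attached to an enantiopure (3S)-chroman. C3 is set earlier by asymmetric hydrogenation of a 2H-chromene-3-carboxylic acid. Methylation and debenzylation finish the synthesis.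

Key step: step 10

Assumption: Ru(OAc)2[(S)-H8-BINAP] is taken to hydrogenate the chromene acid with the facial sense it shows for (E)-2-substituted acrylic acids of the tiglic acid type, which corresponds to the (3R) acid; if a trial run shows the opposite sense, the (R)-ligand is used.

Remark: the spatial arrangement at C3 is the same from compound 8 to the target; the descriptor is R in acid 8 and aldehyde 10 and S elsewhere only because the CIP rank of the exocyclic carbon changes.

Step 1
Reactants: 1 2-methoxybenzene-1,3-diol (2-methoxyresorcinol)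
Product: 3 2,4-dihydroxy-3-methoxybenzaldehyde, via aryl iminium chloride 2 (not isolated)
Conditions: POCl3, DMF, MeCN, 0 °C to rt; then H2O, 50 °C
Reagents that add atoms: N,N-dimethylformamide CN(C)C=O; water O
Why: Vilsmeier–Haack formylation, in which the chloroiminium electrophile can only attack the two equivalent positions that are ortho to one hydroxyl and para to the other, and water then hydrolyses iminium salt 2 to the aldehyde.

Step 2
Reactants: 3 2,4-dihydroxy-3-methoxybenzaldehyde
Product: 4 4-(benzyloxy)-2-hydroxy-3-methoxybenzaldehyde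
Conditions: BnBr (1.05 equiv), NaHCO3, KI (cat.), MeCN, 60 °C
Reagents that add atoms: benzyl bromide BrCc1ccccc1
Why: Williamson etherification with a weak base is selective for the 4-hydroxyl, which is the more acidic (para to the formyl group), whereas the 2-hydroxyl is held in a hydrogen bond to the carbonyl.

Step 3
Reactants: 4 4-(benzyloxy)-2-hydroxy-3-methoxybenzaldehyde; 5 acrylonitrile
Product: 6 7-(benzyloxy)-8-methoxy-2H-chromene-3-carbonitrile
Conditions: DABCO (0.5 equiv), acrylonitrile (neat, excess), 80 °C
Reagents that add atoms: none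
Why: Amine-catalysed Baylis–Hillman/oxa-Michael annulation of a salicylaldehyde with an acceptor alkene, in which aldol-type addition, ring closure by the phenol oxygen and loss of water give the conjugated 2H-chromene.

Step 4
Reactants: 6 7-(benzyloxy)-8-methoxy-2H-chromene-3-carbonitrile
Product: 7 7-(benzyloxy)-8-methoxy-2H-chromene-3-carboxylic acid
Conditions: NaOH (10% aq), EtOH, reflux; then HCl aq to pH 2
Reagents that add atoms: sodium hydroxide [Na+].[OH-]; water O
Why: Alkaline nitrile hydrolysis, to which the aryl benzyl and methyl ethers and the conjugated ring double bond are inert, with the acid precipitating on acidification.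

Step 5
Reactants: 7 7-(benzyloxy)-8-methoxy-2H-chromene-3-carboxylic acid
Product: 8 (3R)-7-(benzyloxy)-8-methoxychroman-3-carboxylic acid
Conditions: Ru(OAc)2[(S)-H8-BINAP] (1 mol%), H2 (10 bar), MeOH, 25 °C; recrystallisation
Reagents that add atoms: none
Why: Carboxylate-directed asymmetric hydrogenation of an α,β-unsaturated acid, in which the substrate binds ruthenium through its carboxylate and the axially chiral diphosphine selects the face of the trisubstituted C3=C4 bond so that C3 is set as R, while the homogeneous catalyst leaves the benzyl ether intact.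

Step 6
Reactants: 8 (3R)-7-(benzyloxy)-8-methoxychroman-3-carboxylic acid
Product: 9 [(3S)-7-(benzyloxy)-8-methoxychroman-3-yl]methanol
Conditions: BH3·SMe2, THF, 0 °C to rt; then MeOH
Reagents that add atoms: none
Why: Borane reduction of a carboxylic acid to the primary alcohol touches no bond at C3 and leaves the aryl ethers alone.

Step 7
Reactants: 9 [(3S)-7-(benzyloxy)-8-methoxychroman-3-yl]methanol
Product: 10 (3R)-7-(benzyloxy)-8-methoxychroman-3-carbaldehyde
Conditions: TEMPO (10 mol%), PhI(OAc)2 (1.1 equiv), CH2Cl2, rt; used at once
Reagents that add atoms: none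
Why: Oxoammonium-mediated (TEMPO) oxidation stops at the aldehyde without any base, which matters because this β-aryloxy aldehyde could lose its C3 configuration by enolisation or reversible retro-oxa-Michael ring opening under basic conditions.

Step 8
Reactants: 10 (3R)-7-(benzyloxy)-8-methoxychroman-3-carbaldehyde
Product: 11 (3S)-7-(benzyloxy)-3-[(E)-2-iodoethenyl]-8-methoxychroman
Conditions: CrCl2 (6 equiv), CHI3 (2 equiv), 1,4-dioxane/THF, 0 °C to rt
Reagents that add atoms: iodoform IC(I)I
Why: Takai iodo-olefination, in which the geminal dichromium species formed from CHI3 and CrCl2 adds to the aldehyde and eliminates to the E-vinyl iodide under non-basic conditions that should leave the α-stereocentre untouched.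

Step 9
Reactants: 11 (3S)-7-(benzyloxy)-3-[(E)-2-iodoethenyl]-8-methoxychroman; 12 dimethyl squarate
Product: 14 4-{(E)-2-[(3S)-7-(benzyloxy)-8-methoxychroman-3-yl]ethenyl}-4-hydroxy-2,3-dimethoxycyclobut-2-en-1-one (both carbinol epimers), via vinyllithium 13 (not isolated)
Conditions: t-BuLi (2.05 equiv), Et2O, −78 °C; cannulate into 12 (1.2 equiv), THF, −78 °C; NH4Cl aq at −78 °C
Reagents that add atoms: none
Why: Iodine–lithium exchange proceeds with retention of alkene geometry and far faster than any ring metalation at −78 °C, and 1,2-addition of vinyllithium 13 to one of the two equivalent carbonyl groups of the squarate is the standard entry to 4-substituted 4-hydroxycyclobutenones; the uncontrolled carbinol centre is destroyed in step 10.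

Step 10
Reactants: 14 4-{(E)-2-[(3S)-7-(benzyloxy)-8-methoxychroman-3-yl]ethenyl}-4-hydroxy-2,3-dimethoxycyclobut-2-en-1-one
Product: 17 2-[(3S)-7-(benzyloxy)-8-methoxychroman-3-yl]-5,6-dimethoxybenzene-1,4-diol, via dienylketene 15 (not isolated), via cyclohexadienone 16 (not isolated)
Conditions: p-xylene (degassed, 0.02 M), Ar, reflux (138 °C); evaporate under Ar and use crude
Reagents that add atoms: none
Why: Heat breaks the C1–C4 bond of the cyclobutenone in a conrotatory 4π ring opening with the hydroxyl turning outward, so the alkenyl arm lies cis to the ketene in 15; the ketene carbon (future C2') then bonds to the chroman-bearing alkene carbon (future C1') in a disrotatory 6π electrocyclisation to give 16, and enolisation aromatises 16 to hydroquinone 17. The closest known reaction type is the Moore rearrangement of 4-alkenyl- and 4-aryl-4-hydroxycyclobutenones to hydroquinones. Ring B is the only ring formed and closes as a six-membered carbocycle by this 6π electrocyclisation, the single new skeletal bond being C1'–C2'. No stereocentre is created, since the sp3 centre of 16 and the carbinol centre of 14 both vanish on aromatisation, and C3 is a non-acidic spectator that no ionic or radical intermediate touches. The step needs outward rotation of the hydroxyl, which the donor character of an oxygen substituent on the breaking bond secures, and an unhindered alkene terminus, which the E geometry secures by pointing the chroman away from the ketene. The regiochemistry cannot vary because all four oxygens of ring B already sit on the squarate carbons.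

Step 11
Reactants: 17 2-[(3S)-7-(benzyloxy)-8-methoxychroman-3-yl]-5,6-dimethoxybenzene-1,4-diol
Product: 18 (3S)-7-(benzyloxy)-8-methoxy-3-(2,3,4,5-tetramethoxyphenyl)chroman
Conditions: Me2SO4 (3 equiv), K2CO3, acetone (degassed), Ar, reflux
Reagents that add atoms: dimethyl sulfate COS(=O)(=O)OC
Why: Williamson methylation of both phenols under exclusion of air, with the benzyl ether keeping O7 from being methylated.

Step 12
Reactants: 18 (3S)-7-(benzyloxy)-8-methoxy-3-(2,3,4,5-tetramethoxyphenyl)chroman
Product: 19 (3S)-8-methoxy-3-(2,3,4,5-tetramethoxyphenyl)chroman-7-ol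
Conditions: H2 (1 atm), 10% Pd/C, EtOAc/MeOH, rt
Reagents that add atoms: none
Why: Catalytic hydrogenolysis cleaves only the benzyl aryl ether, since the methyl ethers and the non-benzylic C2–O bond of the chroman are inert and the neutral conditions cannot epimerise C3.

Compound list
1 | 2-methoxybenzene-1,3-diol | COc1c(O)cccc1O | starting material
2 | [(2,4-dihydroxy-3-methoxyphenyl)methylidene]dimethylammonium chloride | C[N+](C)=Cc1ccc(O)c(OC)c1O.[Cl-] | intermediate
3 | 2,4-dihydroxy-3-methoxybenzaldehyde | O=Cc1ccc(O)c(OC)c1O | intermediate
4 | 4-(benzyloxy)-2-hydroxy-3-methoxybenzaldehyde | O=Cc1ccc(OCc2ccccc2)c(OC)c1O | intermediate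
5 | acrylonitrile | C=CC#N | starting material
6 | 7-(benzyloxy)-8-methoxy-2H-chromene-3-carbonitrile | N#CC1=Cc2ccc(OCc3ccccc3)c(OC)c2OC1 | intermediate
7 | 7-(benzyloxy)-8-methoxy-2H-chromene-3-carboxylic acid | OC(=O)C1=Cc2ccc(OCc3ccccc3)c(OC)c2OC1 | intermediate
8 | (3R)-7-(benzyloxy)-8-methoxychroman-3-carboxylic acid | OC(=O)[C@H]1COc2c(OC)c(OCc3ccccc3)ccc2C1 | intermediate
9 | [(3S)-7-(benzyloxy)-8-methoxychroman-3-yl]methanol | OC[C@H]1COc2c(OC)c(OCc3ccccc3)ccc2C1 | intermediate
10 | (3R)-7-(benzyloxy)-8-methoxychroman-3-carbaldehyde | O=C[C@H]1COc2c(OC)c(OCc3ccccc3)ccc2C1 | intermediate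
11 | (3S)-7-(benzyloxy)-3-[(E)-2-iodoethenyl]-8-methoxychroman | I/C=C/[C@H]1COc2c(OC)c(OCc3ccccc3)ccc2C1 | intermediate
12 | dimethyl squarate (3,4-dimethoxycyclobut-3-ene-1,2-dione) | COC1=C(OC)C(=O)C1=O | starting material
13 | {(E)-2-[(3S)-7-(benzyloxy)-8-methoxychroman-3-yl]ethenyl}lithium | [Li]/C=C/[C@H]1COc2c(OC)c(OCc3ccccc3)ccc2C1 | intermediate
14 | 4-{(E)-2-[(3S)-7-(benzyloxy)-8-methoxychroman-3-yl]ethenyl}-4-hydroxy-2,3-dimethoxycyclobut-2-en-1-one (both carbinol epimers) | COC1=C(OC)C(O)(/C=C/[C@H]2COc3c(OC)c(OCc4ccccc4)ccc3C2)C1=O | intermediate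
15 | (3Z,5E)-6-[(3S)-7-(benzyloxy)-8-methoxychroman-3-yl]-4-hydroxy-2,3-dimethoxyhexa-1,3,5-trien-1-one | O=C=C(OC)/C(OC)=C(O)\C=C\[C@H]1COc2c(OC)c(OCc3ccccc3)ccc2C1 | intermediate
16 | 6-[(3S)-7-(benzyloxy)-8-methoxychroman-3-yl]-4-hydroxy-2,3-dimethoxycyclohexa-2,4-dien-1-one (both C6 epimers) | O=C1C(OC)=C(OC)C(O)=CC1[C@H]2COc3c(OC)c(OCc4ccccc4)ccc3C2 | intermediate
17 | 2-[(3S)-7-(benzyloxy)-8-methoxychroman-3-yl]-5,6-dimethoxybenzene-1,4-diol | Oc1c(OC)c(OC)c(O)cc1[C@H]1COc2c(OC)c(OCc3ccccc3)ccc2C1 | intermediate
18 | (3S)-7-(benzyloxy)-8-methoxy-3-(2,3,4,5-tetramethoxyphenyl)chroman | COc1cc([C@H]2COc3c(OC)c(OCc4ccccc4)ccc3C2)c(OC)c(OC)c1OC | intermediate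
19 | (3S)-8-methoxy-3-(2,3,4,5-tetramethoxyphenyl)chroman-7-ol | COc1cc([C@H]2COc3c(ccc(O)c3OC)C2)c(OC)c(OC)c1OC | target

Total step count: 12. Longest linear sequence: 12 steps (1 to 19); acrylonitrile 5 and dimethyl squarate 12 are bought and enter directly.

Steps most likely to fail

Step 10 (key step). The ketene may be captured by the neighbouring tertiary hydroxyl before it cyclises, or the electron-rich hydroquinone may oxidise or degrade at the temperature needed. The fallback is the alkynyl version of the squarate ring expansion, which closes ring B through a diradical and ends at an air-stable quinone. It sets out from aldehyde 10. Base-free Corey–Fuchs olefination (CBr4, PPh3, CH2Cl2, 0 °C) should give (3S)-7-(benzyloxy)-3-(2,2-dibromoethenyl)-8-methoxychroman F1. Treatment with n-BuLi (2.1 equiv, THF, −78 °C) should convert it into the lithium acetylide F2, which is added in the same flask to dimethyl squarate 12 and quenched cold with NH4Cl to give the 4-alkynyl-4-hydroxycyclobutenone F3. Heating F3 in p-xylene should give the 2-chromanyl-5,6-dimethoxy-1,4-benzoquinone F4 by ring opening, ring closure and transfer of the hydroxyl hydrogen to the ring. Shaking F4 in EtOAc with aqueous Na2S2O4 reduces it to hydroquinone 17, where the route is rejoined before step 11.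

Step 5. The catalyst may discriminate poorly between the two faces of the trisubstituted C3=C4 bond, or favour the wrong one. The fallback is classical resolution and sets out from chromene acid 7. Hydrogenation with Ru(OAc)2(rac-BINAP) under the same conditions should give the racemic chroman-3-carboxylic acid F5. Crystallisation with 1-phenylethylamine (the enantiomer that selects the required 3R acid) from EtOH/EtOAc should deposit the less soluble diastereomeric salt F6. Acidification with HCl aq releases acid 8, where the route is rejoined before step 6.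

Step 8. E-selectivity may erode with the α-branched aldehyde, and a slow reaction on the Lewis-acidic chromium salts may cost the sensitive aldehyde some of its C3 integrity. A minor Z isomer would not be fatal, since both geometries lead to the same aromatic ring, but it should cyclise more slowly. The fallback builds the alkene in two steps through tin and sets out from aldehyde 10. Chromium-mediated stannyl-olefination (Bu3SnCHBr2, CrCl2, LiI, THF/DMF, rt), in which the bulky tin group enforces the E geometry, should give the E-vinylstannane F7. Iododestannylation (I2, CH2Cl2, 0 °C) with retention of geometry then gives vinyl iodide 11, where the route is rejoined before step 9.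

Further compounds
F1 | step 10 | (3S)-7-(benzyloxy)-3-(2,2-dibromoethenyl)-8-methoxychroman | BrC(Br)=C[C@H]1COc2c(OC)c(OCc3ccccc3)ccc2C1
F2 | step 10 | {[(3S)-7-(benzyloxy)-8-methoxychroman-3-yl]ethynyl}lithium | [Li]C#C[C@H]1COc2c(OC)c(OCc3ccccc3)ccc2C1
F3 | step 10 | 4-{[(3S)-7-(benzyloxy)-8-methoxychroman-3-yl]ethynyl}-4-hydroxy-2,3-dimethoxycyclobut-2-en-1-one | COC1=C(OC)C(O)(C#C[C@H]2COc3c(OC)c(OCc4ccccc4)ccc3C2)C1=O
F4 | step 10 | 2-[(3S)-7-(benzyloxy)-8-methoxychroman-3-yl]-5,6-dimethoxycyclohexa-2,5-diene-1,4-dione | COC1=C(OC)C(=O)C([C@H]2COc3c(OC)c(OCc4ccccc4)ccc3C2)=CC1=O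
F5 | step 5 | rac-7-(benzyloxy)-8-methoxychroman-3-carboxylic acid | OC(=O)C1COc2c(OC)c(OCc3ccccc3)ccc2C1
F6 | step 5 | 1-phenylethylammonium (3R)-7-(benzyloxy)-8-methoxychroman-3-carboxylate (the enantiopure amine is drawn without its configuration) | CC([NH3+])c1ccccc1.[O-]C(=O)[C@H]1COc2c(OC)c(OCc3ccccc3)ccc2C1
F7 | step 8 | (3S)-7-(benzyloxy)-8-methoxy-3-[(E)-2-(tributylstannyl)ethenyl]chroman | CCCC[Sn](CCCC)(CCCC)/C=C/[C@H]1COc2c(OC)c(OCc3ccccc3)ccc2C1
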